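Readings and results stem from a simulated flask on assumed constants, noise included.

- In a one-step world each substrate molecule met one fork, reacted or spared. With both hands charged equally, left-handed substrate over right-handed substrate remaining equalled the ratio of their chances of being spared.

| setting | red | blue | teal | flask |
|---|---|---|---|---|
| left-handed substrate | 0.020 M | 0.020 M | 0.010 M | 0.020 M |
| right-handed substrate | 0.020 M | 0.020 M | 0.010 M | 0.020 M |
| reagent | 2 equiv | 2 equiv | 2 equiv | 2.00 equiv |
| precatalyst | 6.3 mol% | 14 mol% | 9.4 mol% | 9.4 mol% |
| remark | run made earlier | run made earlier | run made earlier |  |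
| time |  |  |  | 10 d |

- red (time / d: right-handed substrate / %, left-handed substrate / %): 2.08: 42, 4; 4.00: 35, 1; 6.00: 31, 1; 8.00: 28, 1
- blue (time / d: right-handed substrate / %, left-handed substrate / %): 0.625: 52, 26; 1.67: 43, 0; 3.00: 25, 0; 8.00: 17, 4
- teal (time / d: right-handed substrate / %, left-handed substrate / %): 2.08: 50, 1; 4.00: 39, 0; 6.00: 30, 0; 8.00: 29, 3

(scatter of a reading: 2 percentage points)

- whether the excess of right-handed substrate over left-handed substrate among what is left of the two reaches 80 % by 10 d (no / yes)
- the highest excess of right-handed substrate over left-handed substrate among what is left of the two up to 10 d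

- free catalyst is single-handed; left-handed substrate and right-handed substrate are mirror images of each other, charged as a racemate, each of them at the stated concentration

- I turned the question round: for the answer no, that ratio had to stay above 0.111 throughout the flask's 10 d. I called this the allowed ratio, left-handed over right-handed substrate at the moment the excess equals 80 %.
- I took a left-handed molecule's chance as the right-handed chance raised to the selectivity factor. With right-handed substrate at the red run's 28 % of the two charged, the answer no needed a factor below 4.79.
- The red run's readings at 2.08 d, 4 % left-handed and 42 % right-handed, gave a factor of 14.5, a rough reading given the scatter, but still 3.03 times what no required.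
- So I reckoned yes for the flask, though this gave me no top value. The forecast also said yes, with a top of 97 % (range 90 % to 100 %), “perhaps a little lower if left persists at a small floor”.

The flask gave yes, with a top of >99.9 %.

    free catalyst + left-handed substrate ⇌ catalyst intermediate A (K = 1100 L mol⁻¹, k = 1400 L mol⁻¹ h⁻¹)
    free catalyst + right-handed substrate ⇌ catalyst intermediate B (K = 66.0 L mol⁻¹, k = 78.0 L mol⁻¹ h⁻¹)
    reagent + catalyst intermediate A → free catalyst + left-handed product (k = 79.0 L mol⁻¹ h⁻¹)
    reagent + catalyst intermediate B → free catalyst + right-handed product (k = 36.0 L mol⁻¹ h⁻¹)
    2 reagent → homo dimer (k = 0.170 L mol⁻¹ h⁻¹)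
    free catalyst ⇌ dormant form (K = 1.90, k = 0.00250 h⁻¹)
    precatalyst → free catalyst (k = 0.0180 h⁻¹)

At 0.787 d in the flask, free catalyst was taken up by left-handed substrate 9.2 times as fast as by right-handed substrate, forward steps alone. The flask reached 80 % at 1.38 d, with 45.5 % right-handed substrate, so the allowed ratio put left-handed substrate at 5.05 %. In the blue run the reading at 0.625 d stood at 0.500, above the allowed ratio, and by 1.67 d left-handed substrate read 0 % against 43 % right-handed.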